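**Plan**
1. Retrosynthesis: the acid chain is cut at C4′–C5′ (sp2–sp2) into an (R)-iodoalkene and a C18 enyne, and the enyne at C7′–C8′ (allylic alkylation). The bicyclic core, once a formyl group is placed on C6, is cut across C6–C7 and C5–C10 into an acyclic trienal, which is cut at C1–C10 and at C8–C9.
2. Enabling feature: ring B is a cyclohexene whose only double bond (C8=C9) lies opposite the C5–C6 bond, a Diels–Alder retron. The C1–C2–C3–C4 chain of ring A already joins diene terminus C10 to dienophile carbon C5, so one intramolecular [4+2] event closes rings B and A together and creates C5, C10 and the tetrasubstituted C8=C9 bond.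
3. Forward: but-2-yn-1-ol → stereodefined dienyl iodide → B-alkyl Suzuki coupling with the tether → trienal → rings A and B in one step → removal of the C6 formyl helper → C11 bromide → propargylation → carboalumination/Negishi coupling → desilylation → oxidation to the acid.
4. Stereochemistry: C5 and C10 come from a chiral amine catalyst and the endo transition state of the cycloaddition; C2′ comes from the chiral pool (methyl (S)-3-hydroxy-2-methylpropanoate). Alkene geometry comes from anti-carbomagnesiation (8Z of the triene), the HWE reaction (2E of the enal), syn-carboalumination (5′E) and the Takai olefination (3′E).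

Key step: step 6

Remark: ring carbons carry drimane numbers (ring A = C1–C5, C10; ring B = C5–C10; gem-dimethyl on C4; angular methyl on C10; C11 = first chain carbon on C9) and the acid chain is numbered C1′ (CO2H) to C8′ (= C11); the starting materials, reagents and catalyst named are assumed to be commercially available.

Step 1
Reactants: 1 but-2-yn-1-ol
Product: 3 (2Z)-3-iodo-2-(prop-1-en-2-yl)but-2-en-1-ol, via oxamagnesole chelate 2 (not isolated)
Conditions: isopropenylMgBr (3 equiv), CuI (10 mol %), THF, 0 °C to reflux; then I2, THF, −40 to 0 °C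
Reagents that add atoms: isopropenylmagnesium bromide C=C(C)[Mg]Br; iodine II
Why: Anti-carbomagnesiation of a propargylic alcohol delivers the isopropenyl group to the alkyne carbon next to CH2O and magnesium to the distal carbon within a five-membered alkoxide chelate, so iodinolysis with retention should give the tetrasubstituted iodoalkene with I cis to CH2OH and methyl cis to isopropenyl.

Step 2
Reactants: 3 (2Z)-3-iodo-2-(prop-1-en-2-yl)but-2-en-1-ol
Product: 4 tert-butyl{[(2Z)-3-iodo-2-(prop-1-en-2-yl)but-2-en-1-yl]oxy}dimethylsilane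
Conditions: TBSCl, imidazole, CH2Cl2, 0 °C to rt
Reagents that add atoms: tert-butyldimethylsilyl chloride CC(C)(C)[Si](C)(C)Cl
Why: Standard silylation of a primary allylic alcohol; the silyl ether masks the C11 oxygen through the hydride reduction and later serves directly as the precursor of the allylic bromide.

Step 3
Reactants: 5 2,2-dimethylpent-4-enal
Product: 6 (2E)-N-methoxy-N,4,4-trimethylhepta-2,6-dienamide
Conditions: (EtO)2P(O)CH2C(O)N(OMe)Me, NaH, THF, 0 °C to rt
Reagents that add atoms: diethyl {2-[methoxy(methyl)amino]-2-oxoethyl}phosphonate CCOP(=O)(CC(=O)N(C)OC)OCC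
Why: Horner–Wadsworth–Emmons olefination of a non-enolisable α-quaternary aldehyde with a stabilised phosphonate should give the (E)-enamide and installs the N-methoxy-N-methylamide as a latent aldehyde.

Step 4
Reactants: 6 (2E)-N-methoxy-N,4,4-trimethylhepta-2,6-dienamide; 4 tert-butyl{[(2Z)-3-iodo-2-(prop-1-en-2-yl)but-2-en-1-yl]oxy}dimethylsilane
Product: 8 (2E,8Z)-9-({[tert-butyl(dimethyl)silyl]oxy}methyl)-N-methoxy-N,4,4,8,10-pentamethylundeca-2,8,10-trienamide, via B-alkyl-9-BBN 7 (not isolated)
Conditions: 6, 9-BBN-H (1.1 equiv), THF, 0 °C to rt; then 4, Pd(dppf)Cl2 (5 mol %), AsPh3 (10 mol %), Cs2CO3, DMF/H2O, rt to 45 °C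
Reagents that add atoms: none
Why: B-alkyl Suzuki–Miyaura coupling: 9-BBN hydroborates only the monosubstituted alkene of 6 (anti-Markovnikov), and the primary alkylborane couples with the alkenyl iodide with retention of geometry, which places the tether trans to the isopropenyl group.

Step 5
Reactants: 8 (2E,8Z)-9-({[tert-butyl(dimethyl)silyl]oxy}methyl)-N-methoxy-N,4,4,8,10-pentamethylundeca-2,8,10-trienamide
Product: 9 (2E,8Z)-9-({[tert-butyl(dimethyl)silyl]oxy}methyl)-4,4,8,10-tetramethylundeca-2,8,10-trienal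
Conditions: DIBAL-H (1.3 equiv), THF, −78 °C; aq. Rochelle salt
Reagents that add atoms: none
Why: Hydride reduction of an N-methoxy-N-methylamide stops at the chelated tetrahedral aluminate, which should release the (E)-enal on work-up without touching the silyl ether or the diene.

Step 6
Reactants: 9 (2E,8Z)-9-({[tert-butyl(dimethyl)silyl]oxy}methyl)-4,4,8,10-tetramethylundeca-2,8,10-trienal
Product: 10 (1S,4aS,8aS)-4-({[tert-butyl(dimethyl)silyl]oxy}methyl)-3,4a,8,8-tetramethyl-1,2,4a,5,6,7,8,8a-octahydronaphthalene-1-carbaldehyde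
Conditions: (2S,5S)-5-benzyl-2-tert-butyl-3-methylimidazolidin-4-one·TFA (20 mol %), MeCN/H2O (98:2), −10 °C to rt
Reagents that add atoms: none
Why: Condensation of enal 9 with the secondary amine salt gives the (E)-iminium ion, whose LUMO-lowered C5=C6 π bond undergoes a concerted, asynchronous [4+2] cycloaddition with the tethered C7=C8–C9=C10 diene, and hydrolysis of the product iminium ion releases 10 and the catalyst. The closest known reaction type is the imidazolidinone-catalysed enantioselective type 1 intramolecular Diels–Alder reaction of (2E)-deca-2,7,9-trienals to trans-fused decalins. Ring B (cyclohexene) is closed by the cycloaddition itself through the C6–C7 and C5–C10 bonds, and ring A (cyclohexane) is closed by the same C5–C10 bond across the C1–C4 tether, exo with respect to both π components (fused mode) through a chair-like tether. C5 is controlled by the catalyst, whose benzyl group shields one face of the iminium alkene so that the diene should add to the open face (5S by the accepted model for this catalyst); C10 is controlled relative to C5 by the endo transition state (iminium carbon under the diene, tether anti), which puts the inside methyl of C10 trans to H-5 (trans fusion, 10S), and the transient C6 centre follows from the E-enal. The step needs π-facial, endo/exo and site selectivity: the first comes from the catalyst, the second from the E-dienophile and the endo preference of the iminium ion, the third from the design, since 9 holds a single diene and a single activated alkene (the side-chain diene is added later), the 8Z geometry places the tether outside and the methyl inside on the diene terminus, and the C4 gem-dimethyl group favours the folded conformer. The low temperature should also avoid the [1,5]-hydrogen shift to which the Z-methyl diene would be prone on heating.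

Step 7
Reactants: 10 (1S,4aS,8aS)-4-({[tert-butyl(dimethyl)silyl]oxy}methyl)-3,4a,8,8-tetramethyl-1,2,4a,5,6,7,8,8a-octahydronaphthalene-1-carbaldehyde
Product: 11 tert-butyl(dimethyl){[(4aS,8aS)-2,5,5,8a-tetramethyl-3,4,4a,5,6,7,8,8a-octahydronaphthalen-1-yl]methoxy}silane
Conditions: RhCl(PPh3)3 (1.1 equiv), xylene, 135 °C
Reagents that add atoms: none
Why: Rhodium(I)-mediated decarbonylation (Tsuji–Wilson reaction: oxidative addition into the formyl C–H bond, CO extrusion, C–H reductive elimination) removes the activating group and leaves C6 as a methylene, so no stereocentre of the target is touched.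

Step 8
Reactants: 11 tert-butyl(dimethyl){[(4aS,8aS)-2,5,5,8a-tetramethyl-3,4,4a,5,6,7,8,8a-octahydronaphthalen-1-yl]methoxy}silane
Product: 12 (4aS,8aS)-5-(bromomethyl)-1,1,4a,6-tetramethyl-1,2,3,4,4a,7,8,8a-octahydronaphthalene
Conditions: Ph3PBr2 (1.2 equiv), CH2Cl2, 0 °C to rt
Reagents that add atoms: triphenylphosphine dibromide Br[P+](c1ccccc1)(c1ccccc1)c1ccccc1.[Br-]
Why: Direct conversion of a silyl ether into a bromide by a bromophosphonium salt (Appel-type activation of oxygen, then SN2 displacement at the primary allylic carbon) should give the primary bromide, the favoured allylic isomer because the ring alkene stays tetrasubstituted.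

Step 9
Reactants: 12 (4aS,8aS)-5-(bromomethyl)-1,1,4a,6-tetramethyl-1,2,3,4,4a,7,8,8a-octahydronaphthalene
Product: 14 (4aS,8aS)-5-(but-3-yn-1-yl)-1,1,4a,6-tetramethyl-1,2,3,4,4a,7,8,8a-octahydronaphthalene, via TMS-alkyne 13 (not isolated)
Conditions: 1-(trimethylsilyl)propyne, n-BuLi, THF, −78 to −20 °C; 12, −78 to 0 °C; then MeOH, K2CO3 (cat.), rt
Reagents that add atoms: 1-(trimethylsilyl)propyne CC#C[Si](C)(C)C
Why: SN2 alkylation of the primary allylic bromide by lithiated 1-(trimethylsilyl)propyne at its propargylic carbon forms the C7′–C8′ bond, and methanolysis of the C–Si bond in the same flask should give the terminal alkyne.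

Step 10
Reactants: 15 methyl (2S)-3-hydroxy-2-methylpropanoate
Product: 16 methyl (2S)-3-{[tert-butyl(dimethyl)silyl]oxy}-2-methylpropanoate
Conditions: TBSCl, imidazole, CH2Cl2, 0 °C to rt
Reagents that add atoms: tert-butyldimethylsilyl chloride CC(C)(C)[Si](C)(C)Cl
Why: Standard silylation of the primary alcohol; this carbon becomes the carboxyl carbon C1′ at the end, and the stereocentre is bought with the starting material.

Step 11
Reactants: 16 methyl (2S)-3-{[tert-butyl(dimethyl)silyl]oxy}-2-methylpropanoate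
Product: 17 (2S)-3-{[tert-butyl(dimethyl)silyl]oxy}-2-methylpropanal
Conditions: DIBAL-H (1.05 equiv), CH2Cl2, −78 °C; aq. Rochelle salt
Reagents that add atoms: none
Why: Partial reduction of the ester at −78 °C through the stable tetrahedral aluminate should give the aldehyde without epimerisation of the α-stereocentre.

Step 12
Reactants: 17 (2S)-3-{[tert-butyl(dimethyl)silyl]oxy}-2-methylpropanal
Product: 18 tert-butyl{[(2R,3E)-4-iodo-2-methylbut-3-en-1-yl]oxy}dimethylsilane
Conditions: CrCl2 (6 equiv), CHI3 (2 equiv), THF, 0 °C to rt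
Reagents that add atoms: iodoform IC(I)I
Why: Takai olefination (gem-dichromium reagent from iodoform and CrCl2) should convert the aldehyde into the (E)-iodoalkene under non-basic conditions that leave the α-stereocentre intact (the descriptor changes from S to R only through the priority change).

Step 13
Reactants: 14 (4aS,8aS)-5-(but-3-yn-1-yl)-1,1,4a,6-tetramethyl-1,2,3,4,4a,7,8,8a-octahydronaphthalene; 18 tert-butyl{[(2R,3E)-4-iodo-2-methylbut-3-en-1-yl]oxy}dimethylsilane
Product: 21 tert-butyl({(2R,3E,5E)-2,6-dimethyl-8-[(4aS,8aS)-2,5,5,8a-tetramethyl-3,4,4a,5,6,7,8,8a-octahydronaphthalen-1-yl]octa-3,5-dien-1-yl}oxy)dimethylsilane, via alkenylalane 19 (not isolated), via alkenylzinc chloride 20 (not isolated)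
Conditions: 14, Me3Al (2.5 equiv), Cp2ZrCl2 (0.25 equiv), CH2Cl2, 0 °C to rt; excess Me3Al removed in vacuo; then ZnCl2 (1.0 equiv), 18, Pd(PPh3)4 (5 mol %), THF, rt
Reagents that add atoms: trimethylaluminium C[Al](C)C
Why: Zirconium-catalysed syn-carboalumination of the terminal alkyne (methyl to the internal carbon, aluminium to the terminus) fixes the 5′E trisubstituted alkene, and transmetalation to zinc followed by palladium-catalysed Negishi coupling with 18 should form the C4′–C5′ bond with retention of both alkene geometries.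

Step 14
Reactants: 21 tert-butyl({(2R,3E,5E)-2,6-dimethyl-8-[(4aS,8aS)-2,5,5,8a-tetramethyl-3,4,4a,5,6,7,8,8a-octahydronaphthalen-1-yl]octa-3,5-dien-1-yl}oxy)dimethylsilane
Product: 22 (2R,3E,5E)-2,6-dimethyl-8-[(4aS,8aS)-2,5,5,8a-tetramethyl-3,4,4a,5,6,7,8,8a-octahydronaphthalen-1-yl]octa-3,5-dien-1-ol
Conditions: TBAF, THF, 0 °C to rt
Reagents that add atoms: none
Why: Fluoride-induced cleavage of the primary silyl ether; at the alcohol oxidation level the neighbouring stereocentre is not acidic.

Step 15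
Reactants: 22 (2R,3E,5E)-2,6-dimethyl-8-[(4aS,8aS)-2,5,5,8a-tetramethyl-3,4,4a,5,6,7,8,8a-octahydronaphthalen-1-yl]octa-3,5-dien-1-ol
Product: 24 (2R,3E,5E)-2,6-dimethyl-8-[(4aS,8aS)-2,5,5,8a-tetramethyl-3,4,4a,5,6,7,8,8a-octahydronaphthalen-1-yl]octa-3,5-dienoic acid, via aldehyde 23 (not isolated)
Conditions: TEMPO (20 mol %), PhI(OAc)2 (2.3 equiv), MeCN/pH 7 phosphate buffer (1:1), 0 °C to rt
Reagents that add atoms: water O
Why: TEMPO-catalysed (oxoammonium) oxidation takes the primary alcohol to the aldehyde and, through its hydrate, on to the acid in one operation under buffered near-neutral conditions, so the epimerisable α-methyl-β,γ-unsaturated aldehyde 23 should be consumed as it forms.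

**Compound list**
1 | but-2-yn-1-ol | CC#CCO | starting material
2 | 3-methyl-4-(prop-1-en-2-yl)-2,5-dihydro-1,2-oxamagnesole (cyclic alkenylmagnesium alkoxide) | CC1=C(C(C)=C)CO[Mg]1 | intermediate
3 | (2Z)-3-iodo-2-(prop-1-en-2-yl)but-2-en-1-ol | OC/C(C(C)=C)=C(\I)C | intermediate
4 | tert-butyl{[(2Z)-3-iodo-2-(prop-1-en-2-yl)but-2-en-1-yl]oxy}dimethylsilane | CC(C)(C)[Si](C)(C)OC/C(C(C)=C)=C(\I)C | intermediate
5 | 2,2-dimethylpent-4-enal | C=CCC(C)(C)C=O | starting material
6 | (2E)-N-methoxy-N,4,4-trimethylhepta-2,6-dienamide | C=CCC(C)(C)/C=C/C(=O)N(C)OC | intermediate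
7 | (2E)-7-(9-borabicyclo[3.3.1]nonan-9-yl)-N-methoxy-N,4,4-trimethylhept-2-enamide | CON(C)C(=O)/C=C/C(C)(C)CCCB1C2CCCC1CCC2 | intermediate
8 | (2E,8Z)-9-({[tert-butyl(dimethyl)silyl]oxy}methyl)-N-methoxy-N,4,4,8,10-pentamethylundeca-2,8,10-trienamide | CON(C)C(=O)/C=C/C(C)(C)CCC/C(C)=C(\CO[Si](C)(C)C(C)(C)C)C(C)=C | intermediate
9 | (2E,8Z)-9-({[tert-butyl(dimethyl)silyl]oxy}methyl)-4,4,8,10-tetramethylundeca-2,8,10-trienal | O=C/C=C/C(C)(C)CCC/C(C)=C(\CO[Si](C)(C)C(C)(C)C)C(C)=C | intermediate
10 | (1S,4aS,8aS)-4-({[tert-butyl(dimethyl)silyl]oxy}methyl)-3,4a,8,8-tetramethyl-1,2,4a,5,6,7,8,8a-octahydronaphthalene-1-carbaldehyde | CC1=C(CO[Si](C)(C)C(C)(C)C)[C@@]2(C)CCCC(C)(C)[C@@H]2[C@@H](C=O)C1 | intermediate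
11 | tert-butyl(dimethyl){[(4aS,8aS)-2,5,5,8a-tetramethyl-3,4,4a,5,6,7,8,8a-octahydronaphthalen-1-yl]methoxy}silane | CC1=C(CO[Si](C)(C)C(C)(C)C)[C@@]2(C)CCCC(C)(C)[C@@H]2CC1 | intermediate
12 | (4aS,8aS)-5-(bromomethyl)-1,1,4a,6-tetramethyl-1,2,3,4,4a,7,8,8a-octahydronaphthalene | CC1=C(CBr)[C@@]2(C)CCCC(C)(C)[C@@H]2CC1 | intermediate
13 | trimethyl{4-[(4aS,8aS)-2,5,5,8a-tetramethyl-3,4,4a,5,6,7,8,8a-octahydronaphthalen-1-yl]but-1-yn-1-yl}silane | CC1=C(CCC#C[Si](C)(C)C)[C@@]2(C)CCCC(C)(C)[C@@H]2CC1 | intermediate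
14 | (4aS,8aS)-5-(but-3-yn-1-yl)-1,1,4a,6-tetramethyl-1,2,3,4,4a,7,8,8a-octahydronaphthalene | CC1=C(CCC#C)[C@@]2(C)CCCC(C)(C)[C@@H]2CC1 | intermediate
15 | methyl (2S)-3-hydroxy-2-methylpropanoate | COC(=O)[C@@H](C)CO | starting material
16 | methyl (2S)-3-{[tert-butyl(dimethyl)silyl]oxy}-2-methylpropanoate | COC(=O)[C@@H](C)CO[Si](C)(C)C(C)(C)C | intermediate
17 | (2S)-3-{[tert-butyl(dimethyl)silyl]oxy}-2-methylpropanal | O=C[C@@H](C)CO[Si](C)(C)C(C)(C)C | intermediate
18 | tert-butyl{[(2R,3E)-4-iodo-2-methylbut-3-en-1-yl]oxy}dimethylsilane | I/C=C/[C@@H](C)CO[Si](C)(C)C(C)(C)C | intermediate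
19 | dimethyl{(1E)-2-methyl-4-[(4aS,8aS)-2,5,5,8a-tetramethyl-3,4,4a,5,6,7,8,8a-octahydronaphthalen-1-yl]but-1-en-1-yl}alumane | CC1=C(CC/C(C)=C/[Al](C)C)[C@@]2(C)CCCC(C)(C)[C@@H]2CC1 | intermediate
20 | chloro{(1E)-2-methyl-4-[(4aS,8aS)-2,5,5,8a-tetramethyl-3,4,4a,5,6,7,8,8a-octahydronaphthalen-1-yl]but-1-en-1-yl}zinc | CC1=C(CC/C(C)=C/[Zn]Cl)[C@@]2(C)CCCC(C)(C)[C@@H]2CC1 | intermediate
21 | tert-butyl({(2R,3E,5E)-2,6-dimethyl-8-[(4aS,8aS)-2,5,5,8a-tetramethyl-3,4,4a,5,6,7,8,8a-octahydronaphthalen-1-yl]octa-3,5-dien-1-yl}oxy)dimethylsilane | CC1=C(CC/C(C)=C/C=C/[C@@H](C)CO[Si](C)(C)C(C)(C)C)[C@@]2(C)CCCC(C)(C)[C@@H]2CC1 | intermediate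
22 | (2R,3E,5E)-2,6-dimethyl-8-[(4aS,8aS)-2,5,5,8a-tetramethyl-3,4,4a,5,6,7,8,8a-octahydronaphthalen-1-yl]octa-3,5-dien-1-ol | CC1=C(CC/C(C)=C/C=C/[C@@H](C)CO)[C@@]2(C)CCCC(C)(C)[C@@H]2CC1 | intermediate
23 | (2R,3E,5E)-2,6-dimethyl-8-[(4aS,8aS)-2,5,5,8a-tetramethyl-3,4,4a,5,6,7,8,8a-octahydronaphthalen-1-yl]octa-3,5-dienal | CC1=C(CC/C(C)=C/C=C/[C@@H](C)C=O)[C@@]2(C)CCCC(C)(C)[C@@H]2CC1 | intermediate
24 | (2R,3E,5E)-2,6-dimethyl-8-[(4aS,8aS)-2,5,5,8a-tetramethyl-3,4,4a,5,6,7,8,8a-octahydronaphthalen-1-yl]octa-3,5-dienoic acid | CC1=C(CC/C(C)=C/C=C/[C@@H](C)C(=O)O)[C@@]2(C)CCCC(C)(C)[C@@H]2CC1 | target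

**Step count and risks**
Total: 15 steps. Longest linear sequence: 11 steps (steps 1, 2, 4–9, 13–15, from but-2-yn-1-ol).

Step 6 is the most likely to fail. The cycloaddition may be too slow at the crowded C5–C10 bond, where a neopentyl β-carbon meets a fully substituted diene terminus carrying an inside methyl. Endo/exo control may erode through the developing 1,3-diaxial contact between the C10 methyl and the axial C4 methyl, which would give the cis-fused C10 epimer. Facial discrimination by the catalyst may also be poor. The fallback replaces amine catalysis by auxiliary control under Lewis acid promotion; it sets out from 9 and returns at 10. Pinnick oxidation of 9 (NaClO2, NaH2PO4, 2-methyl-2-butene, t-BuOH/H2O) should give (2E,8Z)-9-({[tert-butyl(dimethyl)silyl]oxy}methyl)-4,4,8,10-tetramethylundeca-2,8,10-trienoic acid F1. Pivaloyl chloride and Et3N (THF, −20 °C) should convert it into the mixed pivalic anhydride F2, which acylates lithiated (4S)-4-benzyl-1,3-oxazolidin-2-one to the N-trienoyl oxazolidinone F3. Me2AlCl (1.4 equiv, CH2Cl2, −30 °C) should then promote the intramolecular Diels–Alder reaction through the chelated s-cis acyl imide, whose benzyl group shields one face, to the trans-fused cycloadduct imide F4 with the same 5S,10S sense. LiBH4 (THF/MeOH, 0 °C) should cleave the auxiliary to the primary alcohol F5, and Dess–Martin oxidation returns aldehyde 10.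

Step 7 is the second risk. Oxidative addition may be slow at the hindered secondary formyl group, and β-hydride elimination from the alkylrhodium hydride may give ring alkenes. The fallback replaces metal-mediated decarbonylation by radical decarboxylation; it sets out from 10 and returns at 11. Pinnick oxidation should give the carboxylic acid F6. Esterification with N-hydroxypyridine-2-thione (EDC, DMAP cat., CH2Cl2, dark) should give the thiohydroxamate ester F7. Barton decarboxylation (visible light, t-BuSH, THF, rt) should then deliver 11, because hydrogen transfer to the secondary C6 radical is faster than any rearrangement through the homoallylic C8=C9 bond.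

Step 15 is the third risk. During the aldehyde stage C2′ may epimerise or the 3′,4′-double bond may move into conjugation. The fallback adjusts the oxidation level on the small fragment and carries the carboxyl group through the coupling; it sets out from 18 and from alkenylzinc chloride 20 (made from 14 as in step 13) and returns at 24. TBAF should convert 18 into (2R,3E)-4-iodo-2-methylbut-3-en-1-ol F8. Jones oxidation (CrO3, H2SO4, acetone, 0 °C), acceptable here because the fragment has no acid-labile diene, should give (2R,3E)-4-iodo-2-methylbut-3-enoic acid F9. Its optical purity can be checked and, if needed, raised by crystallisation of a salt with a chiral amine. TMSCHN2 (MeOH/toluene) should give the methyl ester F10. Negishi coupling of F10 with 20 (Pd(PPh3)4, THF, rt) should give the methyl ester of the target F11. Me3SnOH (1,2-dichloroethane, 70 °C) should convert it into the trimethylstannyl ester F12, which a dilute HCl work-up cleaves to 24.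

**Further compounds**
F1 | step 6 | (2E,8Z)-9-({[tert-butyl(dimethyl)silyl]oxy}methyl)-4,4,8,10-tetramethylundeca-2,8,10-trienoic acid | OC(=O)/C=C/C(C)(C)CCC/C(C)=C(\CO[Si](C)(C)C(C)(C)C)C(C)=C
F2 | step 6 | (2E,8Z)-9-({[tert-butyl(dimethyl)silyl]oxy}methyl)-4,4,8,10-tetramethylundeca-2,8,10-trienoic 2,2-dimethylpropanoic anhydride | CC(C)(C)C(=O)OC(=O)/C=C/C(C)(C)CCC/C(C)=C(\CO[Si](C)(C)C(C)(C)C)C(C)=C
F3 | step 6 | (4S)-4-benzyl-3-[(2E,8Z)-9-({[tert-butyl(dimethyl)silyl]oxy}methyl)-4,4,8,10-tetramethylundeca-2,8,10-trienoyl]-1,3-oxazolidin-2-one | O=C1OC[C@H](Cc2ccccc2)N1C(=O)/C=C/C(C)(C)CCC/C(C)=C(\CO[Si](C)(C)C(C)(C)C)C(C)=C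
F4 | step 6 | (4S)-4-benzyl-3-{[(1S,4aS,8aS)-4-({[tert-butyl(dimethyl)silyl]oxy}methyl)-3,4a,8,8-tetramethyl-1,2,4a,5,6,7,8,8a-octahydronaphthalen-1-yl]carbonyl}-1,3-oxazolidin-2-one | CC1=C(CO[Si](C)(C)C(C)(C)C)[C@@]2(C)CCCC(C)(C)[C@@H]2[C@@H](C(=O)N3C(=O)OC[C@@H]3Cc4ccccc4)C1
F5 | step 6 | [(1S,4aS,8aS)-4-({[tert-butyl(dimethyl)silyl]oxy}methyl)-3,4a,8,8-tetramethyl-1,2,4a,5,6,7,8,8a-octahydronaphthalen-1-yl]methanol | CC1=C(CO[Si](C)(C)C(C)(C)C)[C@@]2(C)CCCC(C)(C)[C@@H]2[C@@H](CO)C1
F6 | step 7 | (1S,4aS,8aS)-4-({[tert-butyl(dimethyl)silyl]oxy}methyl)-3,4a,8,8-tetramethyl-1,2,4a,5,6,7,8,8a-octahydronaphthalene-1-carboxylic acid | CC1=C(CO[Si](C)(C)C(C)(C)C)[C@@]2(C)CCCC(C)(C)[C@@H]2[C@@H](C(=O)O)C1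
F7 | step 7 | 2-sulfanylidenepyridin-1(2H)-yl (1S,4aS,8aS)-4-({[tert-butyl(dimethyl)silyl]oxy}methyl)-3,4a,8,8-tetramethyl-1,2,4a,5,6,7,8,8a-octahydronaphthalene-1-carboxylate | CC1=C(CO[Si](C)(C)C(C)(C)C)[C@@]2(C)CCCC(C)(C)[C@@H]2[C@@H](C(=O)On3ccccc3=S)C1
F8 | step 15 | (2R,3E)-4-iodo-2-methylbut-3-en-1-ol | I/C=C/[C@@H](C)CO
F9 | step 15 | (2R,3E)-4-iodo-2-methylbut-3-enoic acid | I/C=C/[C@@H](C)C(=O)O
F10 | step 15 | methyl (2R,3E)-4-iodo-2-methylbut-3-enoate | I/C=C/[C@@H](C)C(=O)OC
F11 | step 15 | methyl (2R,3E,5E)-2,6-dimethyl-8-[(4aS,8aS)-2,5,5,8a-tetramethyl-3,4,4a,5,6,7,8,8a-octahydronaphthalen-1-yl]octa-3,5-dienoate | CC1=C(CC/C(C)=C/C=C/[C@@H](C)C(=O)OC)[C@@]2(C)CCCC(C)(C)[C@@H]2CC1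
F12 | step 15 | trimethylstannyl (2R,3E,5E)-2,6-dimethyl-8-[(4aS,8aS)-2,5,5,8a-tetramethyl-3,4,4a,5,6,7,8,8a-octahydronaphthalen-1-yl]octa-3,5-dienoate | CC1=C(CC/C(C)=C/C=C/[C@@H](C)C(=O)O[Sn](C)(C)C)[C@@]2(C)CCCC(C)(C)[C@@H]2CC1
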